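The free enzyme charged is a catalyst and stays in the flask through a run, so target made can be counted against that fixed charge.

common to all: starting material 0.050 M

| charge | second substrate | free enzyme | remark | time |
|---|---|---|---|---|
| Wednesday's | 0.067 M | 25 µM | run made earlier |  |
| Saturday's | 0.15 M | 25 µM | run made earlier |  |
| Thursday's | 0.10 M | 38 µM | run made earlier |  |
| flask | 0.100 M | 25 µM |  | 5.0 h |

| run | time / h | target / % | starting material / % |
|---|---|---|---|
| Wednesday's | 1.33 | 11.7 | 52.6 |
| Wednesday's | 1.50 | 10.2 | 46.4 |
| Wednesday's | 2.00 | 11.7 | 39.7 |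
| Wednesday's | 2.50 | 15.6 | 31.7 |
| Wednesday's | 3.00 | 17.5 | 27.0 |
| Saturday's | 1.33 | 9.2 | 51.1 |
| Saturday's | 1.50 | 10.6 | 47.3 |
| Saturday's | 2.00 | 15.3 | 37.8 |
| Saturday's | 2.50 | 15.1 | 31.5 |
| Saturday's | 3.00 | 17.2 | 26.3 |
| Thursday's | 1.33 | 14.5 | 47.7 |
| Thursday's | 1.50 | 13.8 | 45.1 |
| Thursday's | 2.00 | 20.0 | 34.2 |
| Thursday's | 2.50 | 23.7 | 26.8 |
| Thursday's | 3.00 | 25.8 | 21.0 |

(readings scatter by 1 percentage point)

- the numbers in the tables scatter with a standard deviation of 1 percentage point

- time up to 5.0 h at which target stands highest
- the amount of target, in percent of the starting material charged, at that time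

At 3.00 h, target per free enzyme charged per hour reads 117 h⁻¹ in Wednesday's run, 115 h⁻¹ in Saturday's and 113 h⁻¹ in Thursday's, although second substrate and free enzyme differ among them. Their mean, 115 h⁻¹, is the turnover frequency: target made per free enzyme charged per hour, averaged over the first 3.00 h.

Two extreme versions of the flask can be reckoned in the head. If that turnover held throughout, target would climb in a straight line, zero order in starting material, to 28.7% at 5.0 h. If target were instead a fixed share of starting material lost, first order, Wednesday's share of 24.0% and its decay carried on to 5.0 h would give 21.3%. The flask should lie between them. The share is not fixed, since Thursday's reads 32.7%, yet the mean target of Wednesday's and Saturday's runs, which share the flask's free enzyme, reads 10.4% at 1.33 h and 17.3% at 3.00 h, so it climbs more slowly after 1.33 h than before. Carrying that later climb on gives this reckoning's 25.6%, still rising at 5.0 h.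

The forecast differs, giving 20.5% (range 18.5% to 23%) at 5 h, “so 87% consumed × 0.23 gives about 20%”.

    starting material + free enzyme ⇌ first complex (K = 51.0 M⁻¹, k = 3700 M⁻¹ min⁻¹)
    first complex → loaded enzyme + first product (k = 5.17 min⁻¹)
    second substrate + loaded enzyme ⇌ second complex (K = 16.0 M⁻¹, k = 2760 M⁻¹ min⁻¹)
    second complex → free enzyme + target (k = 14.0 min⁻¹)
    starting material ⇌ dormant form (K = 2.76, k = 0.00775 min⁻¹)

The flask gives 27.1% at 5.00 h, an average turnover of 108 h⁻¹. Free enzyme in this flask stood at 25.2% of the catalyst charged at 0.500 h and 59.3% at 5.00 h. In the neighbour flask charged with 4.2 × 10⁻⁵ M of free enzyme, the turnover of 115 h⁻¹ reckons 48.2% at 5.0 h, and that neighbour holds 41.4%.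

The readings stem from a simulated flask with constants of no real substance.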